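**Retrosynthetic overview**
1. Glycybridin C (10) ⇒ bis(1,1-dimethylallyl) aryl ether 9. One double aromatic Claisen rearrangement installs both C-prenyl groups.
2. 9 ⇒ unprenylated tetraol ketone 5, by double Pd-catalysed O-tert-prenylation of the two non-chelated phenols.
3. 5 ⇒ aryl ester 4. The key aryl–C(=O) bond is made by a photo-Fries acyl shift, in which C4 and C6 attack give the same product.
4. 4 ⇒ resorcinol (3) + (R)-4-hydroxyphenyllactic acid (2). 2 ⇒ D-tyrosine (1), the only source of chirality, carried through with retention.
5. No ring is constructed. Both benzene rings are bought.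

Assumption: the SMILES stereocentre is (R) (OH > C=O > CH2Ar > H), which maps onto D-tyrosine. Carbonate 8 is made rather than assumed purchasable.

**Step 1**
Reactants: 1, D-tyrosine
Product: 2, (R)-2-hydroxy-3-(4-hydroxyphenyl)propanoic acid
Conditions: NaNO2 (2 equiv, slow addition), 1 M H2SO4, H2O, 0 °C → rt
Reagents that add atoms: water, O
Why: Diazotisation/hydroxy-dediazoniation of an α-amino acid, where the carboxylate expels N2 to give an α-lactone that water reopens, so two inversions give net retention and the bought (R) centre becomes the (R) carbinol.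

**Step 2**
Reactants: 2, (R)-2-hydroxy-3-(4-hydroxyphenyl)propanoic acid; 3, resorcinol
Product: 4, 3-hydroxyphenyl (R)-2-hydroxy-3-(4-hydroxyphenyl)propanoate
Conditions: one pot: TMSCl (3.5 equiv), pyridine, CH2Cl2, rt; (COCl)2 (1.05 equiv), cat. DMF, 0 °C; 3 (5 equiv), pyridine, THF, −10 → 0 °C; aq. citric acid/THF, rt
Reagents that add atoms: resorcinol (3), Oc1cccc(O)c1 (the TMS groups are lost in the quench)
Why: This is the established transient-silylation/acid-chloride protocol for α-hydroxy acids followed by Einhorn-type O-acylation; excess water-removable resorcinol enforces mono-acylation, and the weak base at low temperature avoids ketene formation, so C2 is untouched.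

**Step 3 (key step)**
Reactants: 4, 3-hydroxyphenyl (R)-2-hydroxy-3-(4-hydroxyphenyl)propanoate
Product: 5, (R)-1-(2,4-dihydroxyphenyl)-2-hydroxy-3-(4-hydroxyphenyl)propan-1-one
Conditions: hν 254 nm (low-pressure Hg, FEP/quartz flow coil), Ar-degassed MeCN (5 mM), 20 °C, tR ≈ 30 min; chromatography removes the minor 2,6-dihydroxy isomer and resorcinol
Reagents that add atoms: none
Why: Proposed new method: a protecting-group-free, stereoretentive photo-Fries shift of an enantiopure, free α-hydroxyacyl group, whose closest known reaction type is the photo-Fries rearrangement of resorcinol monoacetate/monobenzoate to 2,4-dihydroxyaryl ketones; singlet ArO–C(O) homolysis and in-cage recombination occur in picoseconds, far faster than decarbonylation of the α-hydroxyacyl σ-radical (about 10^5–10^7 s^-1), the carbinol carbon never carries spin so (R) is retained, ortho (C6) and para (C4) recombination give the same 2,4-dihydroxy ketone after tautomerisation, and the o-hydroxyaryl ketone formed deactivates by excited-state proton transfer, which shuts off Norrish I cleavage.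

**Step 4**
Reactants: 6, 2-methylbut-3-en-2-ol; 7, di-tert-butyl dicarbonate
Product: 8, tert-butyl 2-methylbut-3-en-2-yl carbonate
Conditions: n-BuLi (1.0 equiv), THF, −78 → 0 °C; then 7, 0 °C → rt
Reagents that add atoms: di-tert-butyl dicarbonate (7), CC(C)(C)OC(=O)OC(=O)OC(C)(C)C
Why: Simple alkoxide acylation (O-Boc formation) of a tertiary allylic alcohol, with no stereochemistry involved.

**Step 5**
Reactants: 5, (R)-1-(2,4-dihydroxyphenyl)-2-hydroxy-3-(4-hydroxyphenyl)propan-1-one; 8, tert-butyl 2-methylbut-3-en-2-yl carbonate (2.4 equiv)
Product: 9, (R)-2-hydroxy-1-[2-hydroxy-4-(2-methylbut-3-en-2-yloxy)phenyl]-3-[4-(2-methylbut-3-en-2-yloxy)phenyl]propan-1-one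
Conditions: Pd(PPh3)4 (8 mol %), THF, 0–5 °C, 3 h
Reagents that add atoms: carbonate 8, CC(C)(C)OC(=O)OC(C)(C)C=C (delivers two C5H9 units; CO2 and t-BuOH are lost)
Why: Tsuji–Trost O-allylation, in which the released t-BuO− is consumed at once by the two free phenols (pKa about 8 and 10) and their phenoxides attack the more substituted π-prenyl terminus under kinetic control at low temperature, while the chelated 2'-OH and the carbinol do not compete and the buffered medium spares the α-ketol centre.

**Step 6**
Reactants: 9, the bis(1,1-dimethylallyl) ether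
Product: 10, glycybridin C, (R)-1-[2,4-dihydroxy-3-(3-methylbut-2-enyl)phenyl]-2-hydroxy-3-[4-hydroxy-3-(3-methylbut-2-enyl)phenyl]propan-1-one
Conditions: degassed PhMe (0.02 M), base-washed sealed tube, 120 °C, 6 h
Reagents that add atoms: none
Why: Double aromatic Claisen [3,3] rearrangement with allyl inversion (tert-prenyl-O → prenyl-C), where the B ring has two equivalent ortho sites, the A ring migrates to C3' because the 2'-OH···O=C chelate fixes C3'=C4' double-bond character (as with 4-allyloxy-2-hydroxyacetophenone → 3-allyl), and neutral aprotic heating avoids enolisation so (R) is kept.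

**Compound list**

| No. | Name | SMILES | Role |
|---|---|---|---|
| 1 | D-tyrosine | N[C@H](Cc1ccc(O)cc1)C(=O)O | starting material |
| 2 | (R)-2-hydroxy-3-(4-hydroxyphenyl)propanoic acid | O[C@H](Cc1ccc(O)cc1)C(=O)O | intermediate |
| 3 | resorcinol | Oc1cccc(O)c1 | starting material |
| 4 | 3-hydroxyphenyl (R)-2-hydroxy-3-(4-hydroxyphenyl)propanoate | O[C@H](Cc1ccc(O)cc1)C(=O)Oc1cccc(O)c1 | intermediate |
| 5 | (R)-1-(2,4-dihydroxyphenyl)-2-hydroxy-3-(4-hydroxyphenyl)propan-1-one | O[C@H](Cc1ccc(O)cc1)C(=O)c1ccc(O)cc1O | intermediate |
| 6 | 2-methylbut-3-en-2-ol | CC(C)(O)C=C | starting material |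
| 7 | di-tert-butyl dicarbonate | CC(C)(C)OC(=O)OC(=O)OC(C)(C)C | starting material |
| 8 | tert-butyl 2-methylbut-3-en-2-yl carbonate | CC(C)(C)OC(=O)OC(C)(C)C=C | intermediate |
| 9 | (R)-2-hydroxy-1-[2-hydroxy-4-(2-methylbut-3-en-2-yloxy)phenyl]-3-[4-(2-methylbut-3-en-2-yloxy)phenyl]propan-1-one | O[C@H](Cc1ccc(OC(C)(C)C=C)cc1)C(=O)c1ccc(OC(C)(C)C=C)cc1O | intermediate |
| 10 | glycybridin C | CC(C)=CCc1cc(C[C@@H](O)C(=O)c2ccc(O)c(CC=C(C)C)c2O)ccc1O | target |

**Step count**
Total: 6 steps.
Longest linear sequence: 5 steps (1 → 2 → 4 → 5 → 9 → 10).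

**Three steps most likely to fail**
1. **Step 3 (proposed new photo-Fries).**
   - Risks: cage escape followed by decarbonylation, C2 recombination giving the 2,6-dihydroxy isomer, and product inner-filter stalling.
   - Fallback (known chemistry): convert 2 into its bis-TBS ether Weinreb amide. Add 2,4-bis(methoxymethoxy)phenyllithium, made from 1-bromo-2,4-bis(methoxymethoxy)benzene by Li–Br exchange, then deprotect to 5.
2. **Step 5 (Pd O-tert-prenylation).**
   - Risks: re-ionisation of the electron-poor 4'-aryl ether to the linear O-prenyl ether, and over-alkylation at 2'-OH.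
   - Fallback: drop π-allyl chemistry. Make the bis(1,1-dimethylpropargyl) ether with 3-chloro-3-methylbut-1-yne/CuCl2/DBU, then semi-hydrogenate with Lindlar catalyst to 9.
3. **Step 6 (double Claisen).**
   - Risks: C5' migration on ring A, loss of isoprene, and thermal erosion of ee.
   - Fallback: carry the prenyl groups in the building blocks instead of using O→C transfer.
     - Ring A: use 2-prenylresorcinol in place of 3, made from 1,3-bis(methoxymethoxy)benzene by ortho-lithiation, prenyl bromide and deprotection. C2 is then blocked.
     - Ring B: use a 3-prenyl acid made by Stille coupling of a 3-iodo-D-tyrosine-derived lactate with tributyl(prenyl)stannane.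
     - Then esterify, rearrange and deprotect.

Check ee by chiral HPLC after steps 3 and 6.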